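Take the gap first: the solid substrate lost minus the product formed, which is material that has left the solid and is not product. I use it to read a rate and a delay from the earlier runs.

| flask | solid substrate | gas phase | catalyst | remark | time |
|---|---|---|---|---|---|
| ochre | 0.13 M | 8.5 mM (held) | 30 mM | run made earlier |  |
| red | 0.30 M | 8.5 mM (held) | 30 mM | run made earlier |  |
| blue | 0.20 M | 8.5 mM (held) | 15 mM | run made earlier |  |
| flask | 0.20 M | 8.5 mM (held) | 30 mM |  | 25 h |

- ochre (time / h: product / %, solid substrate / %): 1.33: 0.2, 98.7; 4.00: 0.7, 96.6; 8.00: 2.3, 94.0; 10.0: 2.8, 93.7; 15.0: 4.3, 91.9
- red (time / h: product / %, solid substrate / %): 1.33: 0, 99.4; 2.50: 0, 98.8; 4.00: 0.9, 98.7; 8.00: 0.5, 97.2; 15.0: 2.4, 96.0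
- blue (time / h: product / %, solid substrate / %): 1.33: 0.2, 99.5; 4.00: 0, 97.6; 8.00: 0.6, 96.6; 10.0: 1.2, 96.8; 15.0: 1.7, 94.6

(each reading ± 0.3 percentage points)

- as a solid, counted per litre of solution: solid substrate
- at the start none of the gas phase is in solution
- at the start none of the solid substrate is in solution

* how much product there is at 25 h, in percent of the solid substrate charged
* concentration of dissolved gas in solution at 25 h, in percent of saturation

At the last reading the gap is 4.94 mM in the ochre run and 4.80 mM in the red run, about equal, with charges of 0.13 M and 0.30 M. So I apply both runs to this flask, which has the same catalyst, and leave the blue run aside.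

I start with the main step alone. Mean product of the ochre and red runs at 15.0 h is 6.39 mM. The gap in the ochre run is 3.51 mM at 4.00 h, and a first-order rise then gives a delay of 3.23 h. From these I get the steady rate, 0.543 mM h⁻¹: product formed per hour once the gap has filled, as a reading with its scatter. Without any delay, this rate gives 6.79 % at 25 h.

Adding dissolution subtracts the delay, which leaves 5.91 %. For the gas I make no separate correction: the rate was read from runs with gas transfer running. I expect dissolved gas near saturation, but no reading measures it.

The forecast gives 5.3 % and 90 %, holding that “the rate barely depends on solid loading”. Its product is lower than mine.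

The flask gives 5.55 % of product, lower than mine, and dissolved gas at 95.5 % of saturation, higher than the forecast.

    gas phase ⇌ dissolved gas, rate k1*(csat - [dissolved gas]) (kL = 1.40 h⁻¹)
    starting material + dissolved gas + catalyst → catalyst + product (k = 380 L² mol⁻² h⁻¹)
    solid substrate ⇌ starting material, rate k3*(cs3 - [starting material]) while solid is left; crystals form when [starting material] > cs3 (solubility = 10.0 mM, k = 0.130 h⁻¹)

In the flask, half of the dissolution's turnover up to the asked time is done by 10.0 h, and starting material stands at 2.74 % at 12.5 h. At 25 h in the flask, with solid substrate at 91.5 %, starting material stands at 2.91 %, made 1.01 times as fast as it is used up, each step taken net, a steady state, and product has climbed since 12.5 h at 0.529 mM h⁻¹ beside my 0.543 mM h⁻¹. For the same flask read at 4.0 d, my rate and delay give 25.2 %, and that flask holds 24.7 %.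

The data are simulated with constants of no real substance, and the scatter is random.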